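**Assumptions (one line each)**
- (2R,3R)-(+)-Taxifolin and (2S)-(−)-eriodictyol are commercially available.
- Electrophilic attack on the benzylated 5-hydroxy/5-alkoxy-7-alkoxy A-ring occurs preferentially at C8 rather than C6. C8 is the less hindered position, flanked by one OBn and the ring oxygen.

## Retrosynthetic overview
1. No rings are formed in this route. Both chroman-4-one rings arrive intact from chiral-pool flavonoids, and only the C3(flavanone)–C8″(taxifolin) sp³–sp² bond is made.
2. That bond is disconnected as an umpolung (enolonium) arylation, not the usual Pd cross-coupling. The eriodictyol-derived TMS enol ether is oxidised by PIFA to a C3 electrophile, and it is trapped by the very nucleophilic phloroglucinol-type C8 of O-benzyl taxifolin. No pre-halogenation is needed.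
3. Stereochemistry: taxifolin supplies (2R,3R) unchanged, and eriodictyol supplies C2 (S). The new C3 (R) is set trans to the C2 aryl group by attack anti to it, backed by thermodynamic epimerisation of any cis isomer.
4. Benzyl ethers protect all phenols and are removed by one global hydrogenolysis.

## Route

**Step 1**
Reactants: 1, (2R,3R)-(+)-taxifolin
Product: 2, 3,7,3′,4′-tetra-O-benzyl-(2R,3R)-taxifolin (5-OH free)
Conditions: BnBr (4.4 equiv), K2CO3, DMF, 25 °C, N2, 16 h
Reagents that add atoms: benzyl bromide, BrCc1ccccc1
Why: Williamson etherification benzylates the four free OH groups, while the 5-OH is locked by its H-bond to C4=O and stays free. Mild base at rt does not touch the trans-2,3 stereocentres, since trans is the thermodynamic isomer.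

**Step 2**
Reactants: 3, (2S)-(−)-eriodictyol
Product: 4, 5,7,3′,4′-tetra-O-benzyl-(2S)-eriodictyol
Conditions: BnBr (5.5 equiv), K2CO3, DMF, 50 °C, N2, 12 h
Reagents that add atoms: benzyl bromide, BrCc1ccccc1
Why: Exhaustive Williamson benzylation gives a fully masked flavanone, and C2 (S) is not involved. The electron-rich 5,7-dialkoxy phenoxide is a poor leaving group, so retro-oxa-Michael ring opening and racemisation are slow.

**Step 3**
Reactants: 4
Product: 5, (2S)-5,7,3′,4′-tetrabenzyloxy-2-aryl-4-(trimethylsilyloxy)-2H-chromene (TMS enol ether, used crude)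
Conditions: TMSOTf (1.5 equiv), Et3N (3 equiv), CH2Cl2, 0 °C, 1 h; non-aqueous workup
Reagents that add atoms: trimethylsilyl triflate, C[Si](C)(C)OS(=O)(=O)C(F)(F)F
Why: Soft silyl-triflate/amine enolisation (Mukaiyama-type) traps the enol without a strong base, so the β-aryloxy ketone does not ring-open, and C2 is not touched. It masks the ketone as an enol ether that is the most oxidisable site in the molecule.

**Step 4**
Reactants: 5 (1.0 equiv) and 2 (2.5 equiv)
Product: 6, protected biflavonoid, with 5″-OH free
Conditions: PhI(OCOCF3)2 (PIFA, 1.1 equiv), HFIP/CH2Cl2 (1:4), −20 → 0 °C, slow addition of 5 to 2 and PIFA; then Et3N (5 equiv), 0 °C, 30 min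
Reagents that add atoms: none (PIFA, TMS and CF3CO2 are all lost; PhI, TMSOCOCF3 and CF3CO2H leave as by-products)
Why: Proposed new method: PIFA activates the silyl enol ether to give a C3-iodanyl ketone (enolonium equivalent). The HFIP-stabilised electrophilic C3 is then attacked by the C8 of 2, a 1,3,5-trioxygenated arene, in a Friedel–Crafts-type step. The closest known reactions are enolonium α-arylation of ketones with electron-rich arenes and Kita-type PIFA/HFIP oxidative couplings. The arene approaches anti to the pseudo-equatorial C2 aryl, and the Et3N treatment epimerises any cis-2,3 product to the thermodynamic trans (2S,3R) isomer. In the trans-diequatorial half-chair, C2-H is not anti-periplanar to the C3 leaving group, so elimination to flavone is disfavoured. Taxifolin stereocentres are untouched, because conditions are acidic and cold and its 3-OBn prevents enolisation-driven oxidation.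

**Step 5**
Reactants: 6
Product: 7, target
Conditions: H2 (1 atm), Pd(OH)2/C (20%), THF/MeOH (1:1), 25 °C, 12 h
Reagents that add atoms: none (H2 only adds hydrogen)
Why: Catalytic hydrogenolysis removes all eight benzyl ethers under neutral conditions, so no stereocentre is epimerised. The aryl ketones and the ring C–O bonds survive these conditions, as in standard flavanone and catechin debenzylations.

## Compound list
1 | (2R,3R)-(+)-taxifolin | Oc1cc(O)c2c(c1)O[C@H](c1ccc(O)c(O)c1)[C@@H](O)C2=O | starting material
2 | 3,7,3′,4′-tetra-O-benzyl-(2R,3R)-taxifolin, 5-OH free | c3ccccc3COc1cc(O)c2c(c1)O[C@H](c1ccc(OCc3ccccc3)c(OCc3ccccc3)c1)[C@@H](OCc1ccccc1)C2=O | intermediate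
3 | (2S)-(−)-eriodictyol | O=C1c2c(O)cc(O)cc2O[C@H](c2ccc(O)c(O)c2)C1 | starting material
4 | 5,7,3′,4′-tetra-O-benzyl-(2S)-eriodictyol | O=C1c2c(OCc3ccccc3)cc(OCc3ccccc3)cc2O[C@H](c2ccc(OCc3ccccc3)c(OCc3ccccc3)c2)C1 | intermediate
5 | (2S)-TMS enol ether of 4 (4-trimethylsilyloxy-2H-chromene) | C[Si](C)(C)OC1=C[C@@H](c2ccc(OCc3ccccc3)c(OCc3ccccc3)c2)Oc2cc(OCc3ccccc3)cc(OCc3ccccc3)c21 | intermediate
6 | protected dimer (octa-O-benzyl minus 5″-OH: seven OBn, 5″-OH free) | O=C1c2c(OCc3ccccc3)cc(OCc3ccccc3)cc2O[C@H](c2ccc(OCc3ccccc3)c(OCc3ccccc3)c2)[C@H]1c1c(OCc2ccccc2)cc(O)c2c1O[C@H](c1ccc(OCc3ccccc3)c(OCc3ccccc3)c1)[C@@H](OCc1ccccc1)C2=O | intermediate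
7 | EANPDB:THYM_00006 | O=C1c2c(O)cc(O)cc2O[C@H](c2ccc(O)c(O)c2)[C@H]1c1c(O)cc(O)c2c1O[C@H](c1ccc(O)c(O)c1)[C@@H](O)C2=O | target

**Count check:** Compound 6 carries eight benzyl groups: four on the eriodictyol unit (5,7,3′,4′) and four on the taxifolin unit (7″,3″,3‴,4‴). Their removal leaves nine OH groups (C30H22O12), matching the target. The stereotags in 6 are the same as in the target at all four stereocentres.

## Totals
- Total steps: 5
- Longest linear sequence: 4 steps (3 → 4 → 5 → 6 → 7); the taxifolin arm is 3 steps (1 → 2 → 6 → 7).

## Three steps most likely to fail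
1. **Step 4, enolonium coupling.** Risks are elimination to flavone, PIFA over-oxidation of the electron-rich rings, C6 versus C8 regiochemistry, and the very congested bond. Fallback: a different approach, Ni-catalysed cross-electrophile coupling (NiBr2·bipy, Zn, DMA) of 3-bromo-4 (from CuBr2) with 8-iodo-2 (from NIS), a radical coupling that needs no I(III).
2. **Step 3, silyl enol ether formation.** The flavanone may ring-open to the chalcone, or the flavene may decompose or aromatise. Fallback: skip the enol silane and use 3-tosyloxy-4 (from PhI(OH)OTs), activated by a Lewis acid in HFIP as the C3 electrophile toward 2.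
3. **Step 2, eriodictyol benzylation.** Base could racemise C2, which cannot be reset later; step 1 carries the same concern for taxifolin. Fallback: change to non-basic benzylation, either benzyl trichloroacetimidate with catalytic TfOH, or Mitsunobu benzylation (BnOH, DIAD, PPh3).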